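Readings and results are simulated with made-up constants.

**Product gap.** Follow the left-handed product minus the right-handed product, and call this difference the gap. Racemisation turns each product into the other, so assume that without fresh product the gap shrinks towards zero.

all flasks: free catalyst 0.66 mM
- beta: left-handed substrate 1 M; right-handed substrate 1 M; solid reagent 1 M; run made earlier
- teal: left-handed substrate 1.0 M; right-handed substrate 1.0 M; solid reagent 2.00 M; time 25 min
- amber: left-handed substrate 1.0 M; right-handed substrate 1.0 M; solid reagent 2.00 M; time 100 min

beta run (percent of the left-handed substrate and right-handed substrate together charged)

| time / min | left-handed product / % | right-handed product / % | left-handed substrate / % |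
|---|---|---|---|
| 1.50 | 0.6 | 0 | 49.4 |
| 5.00 | 2.5 | 0 | 47.4 |
| 8.00 | 4.4 | 1.1 | 45.6 |
| 15.0 | 7.3 | 1.8 | 41.0 |
| 20.0 | 8.1 | 2.4 | 39.6 |
| 25.0 | 9.4 | 3.6 | 39.2 |

(standard deviation of a reading: 0.3 percentage points)

1. the winner by excess of left-handed product over right-handed product in the product; "neither" if no more than 2 percentage points parts them (teal / amber / neither)
2. excess of left-handed product over right-handed product in the product at the end, teal
3. excess of left-handed product over right-handed product in the product at the end, amber

- free catalyst is single-handed; left-handed substrate and right-handed substrate are mirror images of each other, charged as a racemate, each of them at the stated concentration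
- solid, in amounts per volume of the solution: solid reagent
- at the start none of the solid reagent is in solution
- an excess is below zero if the other one leads

**The curve.** Read beta first. Left-handed product reaches 2.5 % by 5.00 min, while right-handed product reads 0 %. Then the gap bends flat: 5.5 percentage points at 15.0 min, 5.8 points at 25.0 min. Beta's left-handed substrate bends as well, losing 4.6 points between 8.00 min and 15.0 min, then 0.4 points between 20.0 min and 25.0 min. Take that as the knee, though the last figure is of the size of the scatter of 0.3 points.

**Halving time.** In beta, right-handed product gains 2.5 points in 17.0 min, with the gap near 5.5 points. That reads as a racemisation constant of 0.0267 min⁻¹. The gap falls at double this constant, so the halving time of the gap, the time in which it drops by a factor of 2 without fresh product, is 13.0 min.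

**My reckoning.** Beta's product took about 0.260 M of reagent, assuming one per product, less than its 1 M of solid. So treat teal as beta at 25.0 min: 5.8 points on a total of 13.0 %, an excess of 44.6 %. Amber runs 75.0 min longer, which is 5.79 halving times. Reckoned with no fresh product and the total held, its gap falls to 0.11 points, an excess of 0.808 %.

**The forecast.** It gives 44 % for teal, −8 % for amber and teal as winner, expecting that “fresh right-handed product could then dominate”. We agree on teal; on amber, my excess stays above zero and the forecast's falls below it.

**The flask.** Teal gives 43.8 %, amber 1.15 %, and teal wins.

    partner + free catalyst + right-handed substrate → free catalyst + right-handed product (k = 0.0920 M⁻² s⁻¹)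
    partner + free catalyst + left-handed substrate → free catalyst + left-handed product (k = 2.30 M⁻² s⁻¹)
    left-handed product ⇌ right-handed product (k = 4.40 × 10⁻⁴ s⁻¹)
    free catalyst → spent catalyst (k = 0.00170 s⁻¹)
    solid reagent ⇌ partner, rate k5*(cs5 - [partner]) while solid is left; crystals form when [partner] > cs5 (solubility = 0.610 M, k = 0.00280 s⁻¹)

**Same gap.** Amber ends 0.34 points above my 0.808 %, and above the forecast's −8 %. Now take the neighbouring flask, amber read at 25 min. Its excess is 43.8 %, on a gap of 5.3 points. Carried forward 75.0 min at the same halving time and reckoned with no fresh product, that gap shrinks to 0.096 points. Free catalyst in that neighbouring flask stands at 7.81 % of its charge.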